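The route rests on cutting C2–C1′, the bond between the pyran C ring and the B ring. C2 adjoins the ring oxygen O1, so a C ring held at the 2-ethoxy-2H-chromene level ionises to the aromatic 1-benzopyrylium cation (rings A and C) with C2 as its electrophilic carbon. C1′, para to O4′, is ipso-nucleophilic as a boronate. In one operation a chiral dihydroxy acid/lanthanide triflate pair transfers the aryl group to C2 enantioselectively. This unites two halves that already carry their benzylated gallates at O7 and O3′. The precursor is a racemic chromene acetal. Hydroboration of the remaining C3=C4 alkene sets C3, and one hydrogenolysis finishes.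

Key step: step 9

Remark on the chemistry: the sense of induction of the tartaric-acid-derived catalyst is assumed by analogy. Both antipodes of tartaric acid are commercial, so the catalyst enantiomer that delivers the drawn C2 configuration is used. Compounds 1, 3 and 8 are taken as catalogue compounds.

Step 1
Reactants: 1 3,4,5-tris(benzyloxy)benzoic acid
Product: 2 3,4,5-tris(benzyloxy)benzoyl chloride
Conditions: (COCl)2, DMF (cat.), CH2Cl2, 0 °C → rt; evaporate
Reagents that add atoms: oxalyl chloride, O=C(Cl)C(=O)Cl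
Why: Vilsmeier-type activation (DMF/oxalyl chloride) should convert the acid into its chloride under conditions that leave the benzyl ethers intact, and no stereocentre is involved.

Step 2
Reactants: 3 2,4,6-trihydroxybenzaldehyde; 2 3,4,5-tris(benzyloxy)benzoyl chloride
Product: 4 4-formyl-3,5-dihydroxyphenyl 3,4,5-tris(benzyloxy)benzoate
Conditions: 2 (1.0 equiv, slow addition), Et3N (1.05 equiv), THF, −20 → 0 °C
Reagents that add atoms: none
Why: Regioselective O-acylation of Schotten–Baumann/Einhorn type, in which the 4-OH (para to CHO) is the most acidic hydroxyl and the only one that neither flanks nor hydrogen-bonds to the formyl group, so one equivalent of base and acyl chloride at low temperature should esterify it alone.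

Step 3
Reactants: 4 4-formyl-3,5-dihydroxyphenyl 3,4,5-tris(benzyloxy)benzoate
Product: 5 3-(benzyloxy)-4-formyl-5-hydroxyphenyl 3,4,5-tris(benzyloxy)benzoate
Conditions: BnOH (1.05 equiv), PPh3, DIAD, THF, 0 °C → rt
Reagents that add atoms: benzyl alcohol, OCc1ccccc1
Why: Mitsunobu etherification runs under essentially neutral conditions that spare the aryl ester, and it should stop after one of the two equivalent ortho-hydroxyls has reacted because the remaining OH is then locked in a strong hydrogen bond to the formyl oxygen.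

Step 4
Reactants: 5 3-(benzyloxy)-4-formyl-5-hydroxyphenyl 3,4,5-tris(benzyloxy)benzoate
Product: 6 3-(benzyloxy)-5-hydroxy-4-[(E)-3-oxoprop-1-enyl]phenyl 3,4,5-tris(benzyloxy)benzoate
Conditions: Ph3P=CHCHO (1.2 equiv), toluene, 80 °C
Reagents that add atoms: (triphenylphosphoranylidene)acetaldehyde, O=CC=P(c1ccccc1)(c1ccccc1)c1ccccc1
Why: Wittig olefination with the stabilised formyl ylide should give the (E)-enal, since the hydrogen-bond-activated salicylaldehyde carbonyl reacts in preference to the enal product and the neutral medium spares the ester.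

Step 5
Reactants: 6 3-(benzyloxy)-5-hydroxy-4-[(E)-3-oxoprop-1-enyl]phenyl 3,4,5-tris(benzyloxy)benzoate
Product: 7 (±)-5-(benzyloxy)-2-ethoxy-2H-chromen-7-yl 3,4,5-tris(benzyloxy)benzoate
Conditions: HC(OEt)3, CSA (5 mol %), EtOH, 40 °C; Et3N quench; Et3N-deactivated silica
Reagents that add atoms: triethyl orthoformate, CCOC(OCC)OCC
Why: Acid-catalysed cycloacetalisation, in which the O-activated enal is a cation delocalised into the oxygenated A ring so that the C3–C4 bond can rotate, the phenol oxygen closes onto C2 (six-membered ring) and ethanol traps the benzopyrylium ion as the racemic mixed acetal.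

Step 6
Reactants: 8 2-(benzyloxy)-5-bromobenzaldehyde
Product: 10 2-(benzyloxy)-5-bromophenol, via aryl formate 9 (not isolated)
Conditions: mCPBA, CH2Cl2, rt; then K2CO3 (cat.), MeOH, rt
Reagents that add atoms: mCPBA, O=C(OO)c1cccc(Cl)c1
Why: Baeyer–Villiger (Dakin-type) oxidation, in which the electron-rich 2-alkoxyaryl group migrates in the Criegee adduct to give formate 9, which catalytic base in methanol transesterifies to the free phenol.

Step 7
Reactants: 10 2-(benzyloxy)-5-bromophenol
Product: 11 [4-(benzyloxy)-3-hydroxyphenyl]boronic acid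
Conditions: B2(OH)4, XPhos-Pd-G2 (1 mol %), XPhos, KOAc, EtOH, 80 °C; dilute HCl work-up
Reagents that add atoms: tetrahydroxydiboron, OB(O)B(O)O
Why: Miyaura-type Pd-catalysed borylation with tetrahydroxydiboron should deliver the boronic acid directly at the C–Br carbon para to OBn, and it tolerates the free phenol.

Step 8
Reactants: 11 [4-(benzyloxy)-3-hydroxyphenyl]boronic acid; 2 3,4,5-tris(benzyloxy)benzoyl chloride
Product: 12 [4-(benzyloxy)-3-{[3,4,5-tris(benzyloxy)benzoyl]oxy}phenyl]boronic acid
Conditions: 2 (1.05 equiv), Et3N, DMAP (cat.), THF, 0 °C → rt; dilute HCl work-up; crystallisation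
Reagents that add atoms: none
Why: DMAP-catalysed acylation of the phenol, in which any mixed anhydride formed at a B–OH group is itself an acyl donor and is hydrolysed on acidic work-up, so only the aryl ester should persist.

Step 9
Reactants: 7 (±)-5-(benzyloxy)-2-ethoxy-2H-chromen-7-yl 3,4,5-tris(benzyloxy)benzoate; 12 [4-(benzyloxy)-3-{[3,4,5-tris(benzyloxy)benzoyl]oxy}phenyl]boronic acid
Product: 15 (2S)-5-(benzyloxy)-2-[4-(benzyloxy)-3-{[3,4,5-tris(benzyloxy)benzoyl]oxy}phenyl]-2H-chromen-7-yl 3,4,5-tris(benzyloxy)benzoate, via diethyl boronate 13 (not isolated), via benzopyrylium ion 14 (not isolated)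
Conditions: 12 (1.5 equiv), EtOH/toluene, azeotropic evaporation; then 7, tartaric acid monoamide (α,β-dihydroxy acid, 10 mol %), Yb(OTf)3 (9 mol %), EtOAc, −20 → 4 °C, dark
Reagents that add atoms: ethanol, CCO (ethoxy groups of intermediate 13 only)
Why: The dihydroxy acid exchanges with 13 to give a more Lewis-acidic chiral dioxaborolane, which together with Yb(OTf)3 pulls ethoxide from C2 of 7 and leaves the aromatic 10π benzopyrylium ion 14 paired with a chiral aryl(ethoxy)borate, and the B-ring aryl then migrates from boron to C2 within this ion pair. This is the known chiral Brønsted acid/Lewis acid catalysed enantioselective addition of aryl boronates to 2-alkoxy-2H-chromenes, a Petasis-type boron-to-oxocarbenium transfer. No ring is closed, since rings A and C are only aromatised transiently and C2 returns to sp3. C2 is the sole new stereocentre and is set by the catalyst, because both enantiomers of racemic 7 converge on planar 14 (the descriptor is S here only because C1′ outranks sp2 C3, and the spatial arrangement is that of 2R in the target). The step needs attack at C2 rather than C4, which is secured by the ion pair forming next to O1 and by the peri 5-OBn group that screens C4, and it needs ipso transfer at C1′, which is secured by the C–B bond and the para 4′-OBn donor. The base-free medium should leave both aryl gallate esters untouched.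

Step 10
Reactants: 15 (2S)-flav-3-ene from step 9
Product: 17 (2R,3S)-5-(benzyloxy)-2-[4-(benzyloxy)-3-{[3,4,5-tris(benzyloxy)benzoyl]oxy}phenyl]-3-hydroxychroman-7-yl 3,4,5-tris(benzyloxy)benzoate, via C3-alkylborane 16 (not isolated)
Conditions: BH3·THF (2 equiv), THF, 0 °C, dark; then H2O, Oxone, THF/H2O, 0 °C → rt
Reagents that add atoms: borane (as BH3·THF), B (boron of intermediate 16 only); potassium peroxymonosulfate (Oxone), [K+].[O-]S(=O)(=O)OO
Why: Hydroboration–oxidation of a flav-3-ene, in which H–B adds syn on the face anti to the C2 aryl group with boron at C3 (β to the electron-rich A ring and next to the C2–O dipole), and base-free Oxone oxidation replaces boron by OH with retention, which sets 3S (2,3-trans) without cleaving the aryl esters.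

Step 11
Reactants: 17 (2R,3S)-octa-O-benzyl flavan-3-ol from step 10
Product: 18 (2R,3S)-catechin 7,3′-di-O-gallate
Conditions: H2 (1 atm), Pd(OH)2/C, THF/MeOH, trace AcOH, rt
Reagents that add atoms: none
Why: Catalytic hydrogenolysis should cleave all eight O-benzyl groups while the aryl esters, the C2–O1 bond and both stereocentres stay untouched under faintly acidic conditions that also suppress 3′→4′ acyl migration.

Compound list
1 | 3,4,5-tris(benzyloxy)benzoic acid | OC(=O)c1cc(OCc2ccccc2)c(OCc2ccccc2)c(OCc2ccccc2)c1 | starting material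
2 | 3,4,5-tris(benzyloxy)benzoyl chloride | ClC(=O)c1cc(OCc2ccccc2)c(OCc2ccccc2)c(OCc2ccccc2)c1 | intermediate
3 | 2,4,6-trihydroxybenzaldehyde | O=Cc1c(O)cc(O)cc1O | starting material
4 | 4-formyl-3,5-dihydroxyphenyl 3,4,5-tris(benzyloxy)benzoate | O=Cc1c(O)cc(OC(=O)c2cc(OCc3ccccc3)c(OCc3ccccc3)c(OCc3ccccc3)c2)cc1O | intermediate
5 | 3-(benzyloxy)-4-formyl-5-hydroxyphenyl 3,4,5-tris(benzyloxy)benzoate | O=Cc1c(O)cc(OC(=O)c2cc(OCc3ccccc3)c(OCc3ccccc3)c(OCc3ccccc3)c2)cc1OCc1ccccc1 | intermediate
6 | 3-(benzyloxy)-5-hydroxy-4-[(E)-3-oxoprop-1-enyl]phenyl 3,4,5-tris(benzyloxy)benzoate | O=C/C=C/c1c(O)cc(OC(=O)c2cc(OCc3ccccc3)c(OCc3ccccc3)c(OCc3ccccc3)c2)cc1OCc1ccccc1 | intermediate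
7 | (±)-5-(benzyloxy)-2-ethoxy-2H-chromen-7-yl 3,4,5-tris(benzyloxy)benzoate (racemic acetal) | CCOC1C=Cc2c(OCc3ccccc3)cc(OC(=O)c3cc(OCc4ccccc4)c(OCc4ccccc4)c(OCc4ccccc4)c3)cc2O1 | intermediate
8 | 2-(benzyloxy)-5-bromobenzaldehyde | O=Cc1cc(Br)ccc1OCc1ccccc1 | starting material
9 | 2-(benzyloxy)-5-bromophenyl formate (not isolated) | O=COc1cc(Br)ccc1OCc1ccccc1 | intermediate
10 | 2-(benzyloxy)-5-bromophenol | Oc1cc(Br)ccc1OCc1ccccc1 | intermediate
11 | [4-(benzyloxy)-3-hydroxyphenyl]boronic acid | OB(O)c1ccc(OCc2ccccc2)c(O)c1 | intermediate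
12 | [4-(benzyloxy)-3-{[3,4,5-tris(benzyloxy)benzoyl]oxy}phenyl]boronic acid | OB(O)c1ccc(OCc2ccccc2)c(OC(=O)c2cc(OCc3ccccc3)c(OCc3ccccc3)c(OCc3ccccc3)c2)c1 | intermediate
13 | diethyl ester of boronic acid 12 (not isolated) | CCOB(OCC)c1ccc(OCc2ccccc2)c(OC(=O)c2cc(OCc3ccccc3)c(OCc3ccccc3)c(OCc3ccccc3)c2)c1 | intermediate
14 | 5-(benzyloxy)-7-{[3,4,5-tris(benzyloxy)benzoyl]oxy}-1-benzopyrylium ion (not isolated; counter-ion is the chiral aryl(ethoxy)borate) | c1cc2c(OCc3ccccc3)cc(OC(=O)c3cc(OCc4ccccc4)c(OCc4ccccc4)c(OCc4ccccc4)c3)cc2[o+]c1 | intermediate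
15 | (2S)-5-(benzyloxy)-2-[4-(benzyloxy)-3-{[3,4,5-tris(benzyloxy)benzoyl]oxy}phenyl]-2H-chromen-7-yl 3,4,5-tris(benzyloxy)benzoate | O=C(Oc1cc(OCc3ccccc3)c2c(c1)O[C@H](c1ccc(OCc3ccccc3)c(OC(=O)c3cc(OCc4ccccc4)c(OCc4ccccc4)c(OCc4ccccc4)c3)c1)C=C2)c1cc(OCc2ccccc2)c(OCc2ccccc2)c(OCc2ccccc2)c1 | intermediate
16 | 2,3-trans C3-alkylborane of 15, BH2 anti to the 2-aryl group (not isolated) | O=C(Oc1cc(OCc3ccccc3)c2c(c1)O[C@H](c1ccc(OCc3ccccc3)c(OC(=O)c3cc(OCc4ccccc4)c(OCc4ccccc4)c(OCc4ccccc4)c3)c1)[C@@H](B)C2)c1cc(OCc2ccccc2)c(OCc2ccccc2)c(OCc2ccccc2)c1 | intermediate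
17 | (2R,3S)-5-(benzyloxy)-2-[4-(benzyloxy)-3-{[3,4,5-tris(benzyloxy)benzoyl]oxy}phenyl]-3-hydroxychroman-7-yl 3,4,5-tris(benzyloxy)benzoate | O=C(Oc1cc(OCc3ccccc3)c2c(c1)O[C@H](c1ccc(OCc3ccccc3)c(OC(=O)c3cc(OCc4ccccc4)c(OCc4ccccc4)c(OCc4ccccc4)c3)c1)[C@@H](O)C2)c1cc(OCc2ccccc2)c(OCc2ccccc2)c(OCc2ccccc2)c1 | intermediate
18 | (2R,3S)-catechin 7,3′-di-O-gallate | O=C(Oc1cc(O)c2c(c1)O[C@H](c1ccc(O)c(OC(=O)c3cc(O)c(O)c(O)c3)c1)[C@@H](O)C2)c1cc(O)c(O)c(O)c1 | target

Total step count: 11. Longest linear sequence: 8 (steps 1, 2, 3, 4, 5, 9, 10, 11).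

Steps most likely to fail

Step 9. Three processes threaten this step:
- Facial discrimination on the bulky, donor-rich benzopyrylium ion may be insufficient.
- Aryl transfer to C4 may compete.
- Configuration may erode through light- or acid-induced ring opening of the 2H-chromene.

The fallback gives up catalyst control and uses a transition-metal cross-coupling followed by resolution. It sets out from 7 and 12.
- Ni(cod)2/PPh3 (base-free, dioxane/t-AmOH, rt to 60 °C) should insert into the C2–OEt bond. The released ethoxide activates the boronic acid for transmetalation, and reductive elimination forms the same C2–C1′ bond.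
- This gives 15 as the racemate, that is together with the (2R)-configured flav-3-ene F1.
- Hydroboration and oxidation as in step 10 should then give 17 together with the (2S,3R)-configured flavan-3-ol F2.
- Preparative chromatography on a chiral stationary phase removes the unwanted antipode, and the route is rejoined at 17.

Step 10. Four processes threaten this step:
- Borane may partly reduce the two aryl esters.
- The esters may be cleaved during the oxidation.
- The C3-borane may undergo β-elimination across C2–O1.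
- Boron may be placed at C4.

The fallback replaces hydroboration by oxidation followed by ionic deoxygenation, both of which tolerate esters. It sets out from 15.
- OsO4 (cat.)/NMO in acetone/H2O should dihydroxylate C3=C4 on the face anti to the 2-aryl group and give the (2R,3S,4S)-2,3-trans-3,4-cis-flavan-3,4-diol F3.
- Et3SiH/TFA in CH2Cl2 (−40 → 0 °C) then ionises only the C4–OH, which gives a benzylic cation stabilised by O1 and O5. Hydride delivery returns the route at 17.

Step 4. The hindered, electron-rich 2,6-dioxygenated aldehyde may olefinate sluggishly, and the less hindered enal product may undergo a second olefination. The fallback closes the ring by an intramolecular Wittig reaction at a lower oxidation level and then raises C2 by C–H hydride abstraction. It sets out from 5.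
- Vinyltriphenylphosphonium bromide with K2CO3 (1 equiv) in MeCN at 60 °C (Schweizer reaction: oxa-Michael addition, then intramolecular Wittig) should give 5-(benzyloxy)-2H-chromen-7-yl 3,4,5-tris(benzyloxy)benzoate F4.
- DDQ with EtOH in CH2Cl2 at 0 °C abstracts hydride from C2. Ethanol traps the benzopyrylium ion and returns the route at 7.

Further compounds
F1 | step 9 | (2R)-5-(benzyloxy)-2-[4-(benzyloxy)-3-{[3,4,5-tris(benzyloxy)benzoyl]oxy}phenyl]-2H-chromen-7-yl 3,4,5-tris(benzyloxy)benzoate (mirror image of 15) | O=C(Oc1cc(OCc3ccccc3)c2c(c1)O[C@@H](c1ccc(OCc3ccccc3)c(OC(=O)c3cc(OCc4ccccc4)c(OCc4ccccc4)c(OCc4ccccc4)c3)c1)C=C2)c1cc(OCc2ccccc2)c(OCc2ccccc2)c(OCc2ccccc2)c1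
F2 | step 9 | (2S,3R)-5-(benzyloxy)-2-[4-(benzyloxy)-3-{[3,4,5-tris(benzyloxy)benzoyl]oxy}phenyl]-3-hydroxychroman-7-yl 3,4,5-tris(benzyloxy)benzoate (mirror image of 17) | O=C(Oc1cc(OCc3ccccc3)c2c(c1)O[C@@H](c1ccc(OCc3ccccc3)c(OC(=O)c3cc(OCc4ccccc4)c(OCc4ccccc4)c(OCc4ccccc4)c3)c1)[C@H](O)C2)c1cc(OCc2ccccc2)c(OCc2ccccc2)c(OCc2ccccc2)c1
F3 | step 10 | (2R,3S,4S)-5-(benzyloxy)-2-[4-(benzyloxy)-3-{[3,4,5-tris(benzyloxy)benzoyl]oxy}phenyl]-3,4-dihydroxychroman-7-yl 3,4,5-tris(benzyloxy)benzoate | O=C(Oc1cc(OCc3ccccc3)c2c(c1)O[C@H](c1ccc(OCc3ccccc3)c(OC(=O)c3cc(OCc4ccccc4)c(OCc4ccccc4)c(OCc4ccccc4)c3)c1)[C@@H](O)[C@H]2O)c1cc(OCc2ccccc2)c(OCc2ccccc2)c(OCc2ccccc2)c1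
F4 | step 4 | 5-(benzyloxy)-2H-chromen-7-yl 3,4,5-tris(benzyloxy)benzoate | C1C=Cc2c(OCc3ccccc3)cc(OC(=O)c3cc(OCc4ccccc4)c(OCc4ccccc4)c(OCc4ccccc4)c3)cc2O1
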